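Ring B is disconnected at its C1–C6 bond instead of being built by substituting a phloroglucinol. The feature exploited is that ring B, read C6(OH)–C5(Me)–C4(OMe)–C3(acyl)–C2(OH), is a polyketide chain isomeric with a 4-methoxy-3-methyl-5-(2-methylpropanoyl)-2-pyranone, with C1 and the bridge CH2 as the side chain on the pyranone's C6. Methoxide opens the lactone and a Claisen closure of the side-chain methylene onto the released ester forms C1–C6, converting the pyranone into aromatic ring B with every substituent in place. The precursor is that pyranone carrying a 2-arylethyl group at C6, the aryl being fully etherified ring A (two benzyl ethers). Hydrogenolysis then gives the target.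

Key step: step 11

Remark: the target has no stereocentre, so none has to be set. In the ring-opened intermediate of the key step the ester and the diketone carbon are cis on the double bond, which is E by the CIP rules because OMe outranks carbon.

Step 1
Reactants: 1 2,4,6-trihydroxytoluene; 2 3-methylbutanoyl chloride
Product: 3 3-methyl-1-(2,4,6-trihydroxy-3-methylphenyl)butan-1-one
Conditions: AlCl3 (4 equiv), PhNO2, 0 to 60 °C; then ice/1 M HCl
Reagents that add atoms: none
Why: Friedel–Crafts acylation of the very electron-rich ring, whose two free carbons are equivalent by symmetry, should stop at the mono-ketone because the chelated acyl group deactivates the ring.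

Step 2
Reactants: 3 3-methyl-1-(2,4,6-trihydroxy-3-methylphenyl)butan-1-one
Product: 4 1-[4,6-bis(benzyloxy)-2-hydroxy-3-methylphenyl]-3-methylbutan-1-one
Conditions: BnBr (2.1 equiv), K2CO3 (2.2 equiv), acetone, reflux
Reagents that add atoms: benzyl bromide, BrCc1ccccc1
Why: Williamson etherification should take the acidic para hydroxyl and the less hindered ortho hydroxyl, while the hydroxyl wedged between the ketone and the ring methyl stays free because its hydrogen bond to the carbonyl is buttressed and its oxygen is shielded on both sides; the regiochemistry is to be checked by NOE from the lone ring proton to both OCH2Ph groups.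

Step 3
Reactants: 4 1-[4,6-bis(benzyloxy)-2-hydroxy-3-methylphenyl]-3-methylbutan-1-one
Product: 5 1-[4,6-bis(benzyloxy)-2-methoxy-3-methylphenyl]-3-methylbutan-1-one
Conditions: MeI (3 equiv), K2CO3 (2 equiv), DMF, 50 °C
Reagents that add atoms: iodomethane, CI
Why: Williamson methylation under forcing dipolar aprotic conditions should break the chelate and alkylate the one remaining phenol, for which no regiochemical choice is left.

Step 4
Reactants: 5 1-[4,6-bis(benzyloxy)-2-methoxy-3-methylphenyl]-3-methylbutan-1-one
Product: 7 2,6-bis(benzyloxy)-4-methoxy-3-methyl-5-(3-methylbutanoyl)benzaldehyde, via aryl iminium chloride 6 (not isolated)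
Conditions: POCl3 (1.5 equiv), DMF, 0 to 50 °C; then aq NaOAc
Reagents that add atoms: N,N-dimethylformamide, CN(C)C=O; water, O
Why: Vilsmeier–Haack formylation should take the single free ring carbon, which lies ortho to two benzyloxy groups and para to the methoxy group, while the hindered ketone is meta to that site, twisted out of conjugation and slow to enolise.

Step 5
Reactants: 7 2,6-bis(benzyloxy)-4-methoxy-3-methyl-5-(3-methylbutanoyl)benzaldehyde
Product: 8 1-[2,4-bis(benzyloxy)-3-(hydroxymethyl)-6-methoxy-5-methylphenyl]-3-methylbutan-1-one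
Conditions: NaBH4 (0.5 equiv), THF/MeOH, −10 °C
Reagents that add atoms: none
Why: Borohydride reduction should be chemoselective for the aldehyde over the ketone, which is flanked by two ortho substituents and a branched alkyl chain.

Step 6
Reactants: 8 1-[2,4-bis(benzyloxy)-3-(hydroxymethyl)-6-methoxy-5-methylphenyl]-3-methylbutan-1-one
Product: 9 1-[2,4-bis(benzyloxy)-3-(bromomethyl)-6-methoxy-5-methylphenyl]-3-methylbutan-1-one
Conditions: PBr3 (0.4 equiv), CH2Cl2, 0 °C; cold aq NaHCO3; used crude at once
Reagents that add atoms: phosphorus tribromide, BrP(Br)Br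
Why: Conversion of an activated benzylic alcohol into the bromide through its phosphite ester should be fast at 0 °C and leaves the aryl ethers and the ketone untouched.

Step 7
Reactants: 10 methylmalonic acid
Product: 11 methylmalonyl dichloride (2-methylpropanedioyl dichloride)
Conditions: SOCl2 (3 equiv), 50 °C; distilled under reduced pressure
Reagents that add atoms: thionyl chloride, O=S(Cl)Cl
Why: Acid chloride formation through the chlorosulfite is standard for malonic acids when the temperature is kept low enough to avoid ketene formation and decarboxylation.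

Step 8
Reactants: 12 5-methylhexane-2,4-dione; 11 methylmalonyl dichloride
Product: 14 4-hydroxy-3,6-dimethyl-5-(2-methylpropanoyl)-2H-pyran-2-one, via acylated acid chloride 13 (not isolated)
Conditions: CH2Cl2, rt to 40 °C, N2 sweep
Reagents that add atoms: none
Why: This is the known pyranone synthesis from 1,3-diketones and malonyl dichlorides (C-acylation of the enolised diketone, then lactonisation of the second acid chloride onto an enol oxygen); closure through the less hindered acetyl-derived oxygen should place methyl at C6, and any 6-isopropyl isomer is removed here by chromatography.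

Step 9
Reactants: 14 4-hydroxy-3,6-dimethyl-5-(2-methylpropanoyl)-2H-pyran-2-one
Product: 15 4-methoxy-3,6-dimethyl-5-(2-methylpropanoyl)-2H-pyran-2-one
Conditions: Me2SO4 (1.2 equiv), K2CO3 (1.5 equiv), acetone, reflux
Reagents that add atoms: dimethyl sulfate, COS(=O)(=O)OC
Why: O-Alkylation of the potassium salt of the vinylogous acid with a sulfate ester should give the 4-methoxy-2-pyranone, as is usual for 4-hydroxy-2-pyranones under these conditions.

Step 10
Reactants: 15 4-methoxy-3,6-dimethyl-5-(2-methylpropanoyl)-2H-pyran-2-one; 9 1-[2,4-bis(benzyloxy)-3-(bromomethyl)-6-methoxy-5-methylphenyl]-3-methylbutan-1-one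
Product: 17 6-{2-[2,6-bis(benzyloxy)-4-methoxy-3-methyl-5-(3-methylbutanoyl)phenyl]ethyl}-4-methoxy-3-methyl-5-(2-methylpropanoyl)-2H-pyran-2-one, via lithium dienolate 16 (not isolated)
Conditions: 15 (1.4 equiv), LiN(SiMe3)2 (1.35 equiv), THF, −78 °C; then 9 (1.0 equiv), DMPU, −78 to 0 °C
Reagents that add atoms: none
Why: Vinylogous enolate alkylation: the C6 methyl, conjugated to both the lactone and the C5 ketone, is the most acidic site, and its lithium dienolate should be benzylated at the exocyclic carbon, the only position that restores the pyranone; the weakly basic enolate leaves the hindered ring A ketone alone and the excess of 15 suppresses double alkylation.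

Step 11
Reactants: 17 6-{2-[2,6-bis(benzyloxy)-4-methoxy-3-methyl-5-(3-methylbutanoyl)phenyl]ethyl}-4-methoxy-3-methyl-5-(2-methylpropanoyl)-2H-pyran-2-one
Product: 20 1-[2,4-bis(benzyloxy)-3-{[2,6-dihydroxy-4-methoxy-3-methyl-5-(2-methylpropanoyl)phenyl]methyl}-6-methoxy-5-methylphenyl]-3-methylbutan-1-one, via ring-opened keto ester 18 (not isolated), via cyclohexenedione 19 (not isolated)
Conditions: Mg(OMe)2 (6 equiv), MeOH/THF, reflux, Ar; then cold 1 M HCl
Reagents that add atoms: none
Why: Proposed new method: magnesium-bound methoxide adds to the lactone carbonyl of 17 and expels the ring oxygen as the chelated enolate of a 1,3-diketone, giving the (2E)-3-methoxyacrylate 18 with ester and diketone held cis; a second deprotonation at the ketone-flanking CH2 of the arylethyl chain (future C1 of ring B) and attack of that carbon on the ester carbonyl (future C6) with loss of methoxide gives 19, which enolises to the magnesium phenoxide of 20. The closest known reactions are the Mg(OMe)2 opening of 4-methoxy-2-pyranones to 3-methoxy-5-oxoenoates, the Claisen cyclisation of polyketo esters to acylphloroglucinols and the terminal acylation of 1,3-diketone dianions by esters; new here is a singly activated methylene nucleophile on a 5-acyl-4-methoxypyranone. Ring B closes in a 6-(enolendo)-exo-trig Claisen mode, and no stereocentre results because both sp3 ring carbons of 19 become aromatic. The step needs attack by the chain methylene and not by the 2-methylpropanoyl methine: the methylene is less hindered and more easily metallated, closure through the methine would give a gem-dimethyl trione that cannot aromatise and can reopen by retro-Claisen cleavage, whereas the chelated phenoxide forms irreversibly. The C4 methoxy group is never unmasked, and methoxide in methanol makes any addition–elimination at that carbon degenerate. The fully etherified ring A cannot ionise, which excludes base-induced scrambling of the methylene bridge.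

Step 12
Reactants: 20 1-[2,4-bis(benzyloxy)-3-{[2,6-dihydroxy-4-methoxy-3-methyl-5-(2-methylpropanoyl)phenyl]methyl}-6-methoxy-5-methylphenyl]-3-methylbutan-1-one
Product: 21 1-[3-{[2,6-dihydroxy-4-methoxy-3-methyl-5-(2-methylpropanoyl)phenyl]methyl}-2,4-dihydroxy-6-methoxy-5-methylphenyl]-3-methylbutan-1-one (CNP0265841.0)
Conditions: H2 (1 atm), 10% Pd/C, EtOAc/MeOH, rt
Reagents that add atoms: none
Why: Hydrogenolysis of the two aryl benzyl ethers over palladium on carbon under neutral conditions should leave the chelated aryl ketones and the diarylmethane untouched and avoids the base-induced scrambling known for methylene-bridged phloroglucinols.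

Compound list
1 | 2,4,6-trihydroxytoluene | Cc1c(O)cc(O)cc1O | starting material
2 | 3-methylbutanoyl chloride | CC(C)CC(=O)Cl | starting material
3 | 3-methyl-1-(2,4,6-trihydroxy-3-methylphenyl)butan-1-one | CC(C)CC(=O)c1c(O)cc(O)c(C)c1O | intermediate
4 | 1-[4,6-bis(benzyloxy)-2-hydroxy-3-methylphenyl]-3-methylbutan-1-one | CC(C)CC(=O)c1c(OCc2ccccc2)cc(OCc2ccccc2)c(C)c1O | intermediate
5 | 1-[4,6-bis(benzyloxy)-2-methoxy-3-methylphenyl]-3-methylbutan-1-one | CC(C)CC(=O)c1c(OCc2ccccc2)cc(OCc2ccccc2)c(C)c1OC | intermediate
6 | {[2,6-bis(benzyloxy)-4-methoxy-3-methyl-5-(3-methylbutanoyl)phenyl]methylidene}dimethylammonium chloride | C[N+](C)=Cc1c(OCc2ccccc2)c(C)c(OC)c(C(=O)CC(C)C)c1OCc1ccccc1.[Cl-] | intermediate (not isolated)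
7 | 2,6-bis(benzyloxy)-4-methoxy-3-methyl-5-(3-methylbutanoyl)benzaldehyde | O=Cc1c(OCc2ccccc2)c(C)c(OC)c(C(=O)CC(C)C)c1OCc1ccccc1 | intermediate
8 | 1-[2,4-bis(benzyloxy)-3-(hydroxymethyl)-6-methoxy-5-methylphenyl]-3-methylbutan-1-one | OCc1c(OCc2ccccc2)c(C)c(OC)c(C(=O)CC(C)C)c1OCc1ccccc1 | intermediate
9 | 1-[2,4-bis(benzyloxy)-3-(bromomethyl)-6-methoxy-5-methylphenyl]-3-methylbutan-1-one | BrCc1c(OCc2ccccc2)c(C)c(OC)c(C(=O)CC(C)C)c1OCc1ccccc1 | intermediate
10 | methylmalonic acid | CC(C(=O)O)C(=O)O | starting material
11 | methylmalonyl dichloride | CC(C(=O)Cl)C(=O)Cl | intermediate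
12 | 5-methylhexane-2,4-dione | CC(C)C(=O)CC(C)=O | starting material
13 | 4-acetyl-2,6-dimethyl-3,5-dioxoheptanoyl chloride (configurationally labile, unspecified) | CC(C)C(=O)C(C(C)=O)C(=O)C(C)C(=O)Cl | intermediate (not isolated)
14 | 4-hydroxy-3,6-dimethyl-5-(2-methylpropanoyl)-2H-pyran-2-one | CC(C)C(=O)C1=C(C)OC(=O)C(C)=C1O | intermediate
15 | 4-methoxy-3,6-dimethyl-5-(2-methylpropanoyl)-2H-pyran-2-one | COC1=C(C)C(=O)OC(C)=C1C(=O)C(C)C | intermediate
16 | lithium dienolate of 15 from deprotonation of the C6 methyl group (drawn as the C5-acyl enolate with an exocyclic C6 methylidene) | [Li+].[O-]C(C(C)C)=C1C(OC)=C(C)C(=O)OC1=C | intermediate (not isolated)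
17 | 6-{2-[2,6-bis(benzyloxy)-4-methoxy-3-methyl-5-(3-methylbutanoyl)phenyl]ethyl}-4-methoxy-3-methyl-5-(2-methylpropanoyl)-2H-pyran-2-one | COC1=C(C)C(=O)OC(CCc2c(OCc3ccccc3)c(C)c(OC)c(C(=O)CC(C)C)c2OCc2ccccc2)=C1C(=O)C(C)C | intermediate
18 | methyl (2E)-7-[2,6-bis(benzyloxy)-4-methoxy-3-methyl-5-(3-methylbutanoyl)phenyl]-3-methoxy-2-methyl-4-(2-methylpropanoyl)-5-oxohept-2-enoate (present as its magnesium enolate; C4 labile) | COC(=O)/C(C)=C(OC)\C(C(=O)C(C)C)C(=O)CCc1c(OCc2ccccc2)c(C)c(OC)c(C(=O)CC(C)C)c1OCc1ccccc1 | intermediate (not isolated)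
19 | 2-{[2,6-bis(benzyloxy)-4-methoxy-3-methyl-5-(3-methylbutanoyl)phenyl]methyl}-5-methoxy-4-methyl-6-(2-methylpropanoyl)cyclohex-4-ene-1,3-dione (both sp3 ring carbons labile) | COC1=C(C)C(=O)C(Cc2c(OCc3ccccc3)c(C)c(OC)c(C(=O)CC(C)C)c2OCc2ccccc2)C(=O)C1C(=O)C(C)C | intermediate (not isolated)
20 | 1-[2,4-bis(benzyloxy)-3-{[2,6-dihydroxy-4-methoxy-3-methyl-5-(2-methylpropanoyl)phenyl]methyl}-6-methoxy-5-methylphenyl]-3-methylbutan-1-one | COc1c(C)c(O)c(Cc2c(OCc3ccccc3)c(C)c(OC)c(C(=O)CC(C)C)c2OCc2ccccc2)c(O)c1C(=O)C(C)C | intermediate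
21 | 1-[3-{[2,6-dihydroxy-4-methoxy-3-methyl-5-(2-methylpropanoyl)phenyl]methyl}-2,4-dihydroxy-6-methoxy-5-methylphenyl]-3-methylbutan-1-one | COc1c(C)c(O)c(Cc2c(O)c(C)c(OC)c(C(=O)C(C)C)c2O)c(O)c1C(=O)CC(C)C | target

Total step count: 12. Longest linear sequence: 9 (steps 1 to 6, 10, 11, 12); steps 7 to 9 form the side branch.

Steps most likely to fail

Step 11 (proposed new method). The magnesium diketonate of 18 may fail to ionise a second time at the chain methylene, so that the material only equilibrates between the open ester and the two isomeric pyranones, or closure may occur through the methine. The fallback sets out from 1 and 8, returns at 20 and uses the known Friedel–Crafts benzylation of an acylphloroglucinol. Compound 1 is acylated with 2-methylpropanoyl chloride (AlCl3, PhNO2) to 2-methyl-1-(2,4,6-trihydroxy-3-methylphenyl)propan-1-one F1. F1 is dibenzylated as in step 2 to 1-[4,6-bis(benzyloxy)-2-hydroxy-3-methylphenyl]-2-methylpropan-1-one F2 and methylated as in step 3 to 1-[4,6-bis(benzyloxy)-2-methoxy-3-methylphenyl]-2-methylpropan-1-one F3. Hydrogenolysis (H2, 10% Pd/C) gives 1-(4,6-dihydroxy-2-methoxy-3-methylphenyl)-2-methylpropan-1-one F4. The single free ring carbon of F4 is then alkylated by the benzylic cation from alcohol 8 (catalytic BF3·OEt2 or Sc(OTf)3, CH2Cl2, 0 °C) to give 20. Ring A carries no free hydroxyl, so only the cross-coupled diarylmethane can form.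

Step 10. The stabilised dienolate may react too slowly with the hindered bromide, so that ionisation of the bromide or double alkylation takes over. The fallback sets out from 9 and 12 and returns at 17, building the pyranone after the carbon–carbon bond. Compound 12 is converted with LiN(iPr)2 (2.1 equiv, THF, 0 °C) into dilithium 5-methylhexane-2,4-dione-1,3-diide F5, which is used in excess and alkylated at its terminal carbon by 9 to give 1-[2,6-bis(benzyloxy)-4-methoxy-3-methyl-5-(3-methylbutanoyl)phenyl]-6-methylheptane-3,5-dione F6. Treatment with 11 as in step 8 gives 6-{2-[2,6-bis(benzyloxy)-4-methoxy-3-methyl-5-(3-methylbutanoyl)phenyl]ethyl}-4-hydroxy-3-methyl-5-(2-methylpropanoyl)-2H-pyran-2-one F7, and Me2SO4/K2CO3 then gives 17. Either direction of ring closure is acceptable in this variant, since both pyranones open to the same diketo ester in step 11.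

Step 2. Discrimination between the two ketone-flanking hydroxyls may be poor, which would give the wrong dibenzyl ether alongside 4. The fallback sets out from 1 and returns at 7, so it also replaces steps 1, 3 and 4; it fixes the methoxy position with a formyl group instead. Vilsmeier–Haack reaction of 1 (POCl3, DMF) gives [(2,4,6-trihydroxy-3-methylphenyl)methylidene]dimethylammonium chloride F8, hydrolysed to 2,4,6-trihydroxy-3-methylbenzaldehyde F9. The hydroxyl para to the formyl group is the most acidic and the only one without a hydrogen bond to it; it is methylated with one equivalent of Me2SO4 (K2CO3, acetone, rt) to 2,6-dihydroxy-4-methoxy-3-methylbenzaldehyde F10. Friedel–Crafts acylation of the last free ring carbon with 2 (TiCl4, CH2Cl2) gives 2,6-dihydroxy-4-methoxy-3-methyl-5-(3-methylbutanoyl)benzaldehyde F11. Benzylation of both remaining hydroxyls (BnBr, K2CO3, DMF, 60 °C) gives 7 with no regiochemical choice left.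

Further compounds
F1 | step 11 | 2-methyl-1-(2,4,6-trihydroxy-3-methylphenyl)propan-1-one | CC(C)C(=O)c1c(O)cc(O)c(C)c1O
F2 | step 11 | 1-[4,6-bis(benzyloxy)-2-hydroxy-3-methylphenyl]-2-methylpropan-1-one | CC(C)C(=O)c1c(OCc2ccccc2)cc(OCc2ccccc2)c(C)c1O
F3 | step 11 | 1-[4,6-bis(benzyloxy)-2-methoxy-3-methylphenyl]-2-methylpropan-1-one | CC(C)C(=O)c1c(OCc2ccccc2)cc(OCc2ccccc2)c(C)c1OC
F4 | step 11 | 1-(4,6-dihydroxy-2-methoxy-3-methylphenyl)-2-methylpropan-1-one | CC(C)C(=O)c1c(O)cc(O)c(C)c1OC
F5 | step 10 | dilithium 5-methylhexane-2,4-dione-1,3-diide | [Li+].[Li+].[CH2-]C(=O)[CH-]C(=O)C(C)C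
F6 | step 10 | 1-[2,6-bis(benzyloxy)-4-methoxy-3-methyl-5-(3-methylbutanoyl)phenyl]-6-methylheptane-3,5-dione | CC(C)C(=O)CC(=O)CCc1c(OCc2ccccc2)c(C)c(OC)c(C(=O)CC(C)C)c1OCc1ccccc1
F7 | step 10 | 6-{2-[2,6-bis(benzyloxy)-4-methoxy-3-methyl-5-(3-methylbutanoyl)phenyl]ethyl}-4-hydroxy-3-methyl-5-(2-methylpropanoyl)-2H-pyran-2-one | CC(C)C(=O)C1=C(CCc2c(OCc3ccccc3)c(C)c(OC)c(C(=O)CC(C)C)c2OCc2ccccc2)OC(=O)C(C)=C1O
F8 | step 2 | [(2,4,6-trihydroxy-3-methylphenyl)methylidene]dimethylammonium chloride | C[N+](C)=Cc1c(O)cc(O)c(C)c1O.[Cl-]
F9 | step 2 | 2,4,6-trihydroxy-3-methylbenzaldehyde | O=Cc1c(O)cc(O)c(C)c1O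
F10 | step 2 | 2,6-dihydroxy-4-methoxy-3-methylbenzaldehyde | O=Cc1c(O)cc(OC)c(C)c1O
F11 | step 2 | 2,6-dihydroxy-4-methoxy-3-methyl-5-(3-methylbutanoyl)benzaldehyde | O=Cc1c(O)c(C)c(OC)c(C(=O)CC(C)C)c1O
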